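The free catalyst is the selector here: it is single-handed, and it couples both mirror substrates with the coupling partner. Elm and birch are my two earlier runs of that coupling.

common to all: left-handed substrate 0.050 M; right-handed substrate 0.050 M; free catalyst 0.25 mM

| flask | coupling partner | precatalyst | remark | time |
|---|---|---|---|---|
| elm | 0.20 M | 0.067 mM | run made earlier |  |
| birch | 0.20 M | 0.15 mM | run made earlier |  |
| red | 0.200 M | 0.10 mM |  | 25 h |
| ochre | 0.200 M | 0.10 mM |  | 8.0 h |

| run | time / h | left-handed product / % | right-handed product / % |
|---|---|---|---|
| elm | 2.50 | 28 | 13 |
| elm | 5.00 | 37 | 16 |
| elm | 8.00 | 44 | 23 |
| elm | 15.0 | 44 | 29 |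
| elm | 30.0 | 49 | 32 |
| birch | 2.50 | 34 | 12 |
| birch | 5.00 | 35 | 20 |
| birch | 8.00 | 38 | 23 |
| birch | 15.0 | 47 | 27 |
| birch | 30.0 | 46 | 31 |

(scatter of a reading: 1.5 percentage points)

- free catalyst is single-handed; left-handed substrate and right-handed substrate are mirror images of each other, charged as a racemate, each of them at the stated concentration
- an excess is below zero if the other one leads

- which one finishes higher in excess of left-handed product over right-handed product in the product ("neither" within 2 percentage points) (red / ochre / neither)
- excess of left-handed product over right-handed product in the product at the end, red
- excess of left-handed product over right-handed product in the product at the end, ochre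

Red and ochre share one charge, with [precatalyst] of 0.10 mM between elm's 0.067 mM and birch's 0.15 mM. Birch leads elm in left-handed product at 2.50 h, 34 % against 28 %, but trails at 8.00 h, 38 % against 44 %, so I pool the runs.

At any moment both steps share [coupling partner] and [free catalyst], so the left-handed rate over the right-handed rate is s·[left-handed substrate]/[right-handed substrate]. Here s is the selectivity factor, which acts like a copolymerization reactivity ratio. As long as each substrate is lost through its own coupling step, s equals the ratio of the logarithms of what remains of each substrate, and the pooled readings at 8.00 h give 2.78.

By this reading the excess starts at a ceiling of 47.1 %. It then drifts down, since the left-handed substrate falls faster. The pooled readings tighten this: 33.3 % at 5.00 h, 23.8 % at 15.0 h, 20.3 % at 30.0 h. So I place ochre between the first two, and my own point from its time is 28.1 %. I place red between the last two. Ochre's lower bound is red's upper bound, so I commit to ochre.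

The forecast also says ochre, with 21 % for red and 29 % for ochre, on the ground that “The excess falls with time as the slower enantiomer catches up”. Both values sit inside my brackets, and its ochre stands above my point.

The flask gives ochre: 21.1 % for red and 30.2 % for ochre.

    coupling partner + racemization catalyst → spent catalyst (k = 0.0778 L mol⁻¹ h⁻¹)
    coupling partner + precatalyst → racemization catalyst + spent reagent (k = 0.0706 L mol⁻¹ h⁻¹)
    coupling partner + free catalyst + right-handed substrate → free catalyst + right-handed product (k = 3280 L² mol⁻² h⁻¹)
    coupling partner + free catalyst + left-handed substrate → free catalyst + left-handed product (k = 9770 L² mol⁻² h⁻¹)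
    2 coupling partner → self-condensation product (k = 0.597 L mol⁻¹ h⁻¹)
    left-handed substrate + racemization catalyst ⇌ right-handed substrate + racemization catalyst, rate k6*[racemization catalyst]*[left-handed substrate] forward; the back reaction follows from the equilibrium constant (k = 59.8 L mol⁻¹ h⁻¹)

In ochre both coupling steps ran while coupling partner lasted, down to 23.2 % of its charge at 8.00 h, with half of the right-handed turnover up to that time done by 2.10 h. Beside them self-condensation in ochre drew coupling partner at 2.0 times the left-handed step's rate at the start, and racemization catalyst stood at 4.77 % of the precatalyst charged by 8.00 h. Through s, ochre's 22.1 % of right-handed product gives 40.2 % of left-handed product and an excess of 29.1 %.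

Ochre read at 2.0 h holds 10.7 % of right-handed product, so s gives 24.4 % of left-handed product and an excess of 39.0 %. The computed flask stands at 25.6 % and 41.0 %.

Readings and results were computed for substances that don't exist; the scatter is artificial.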